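The runs stem from a simulated flask for substances that don't exist, noise included.

Turn the question round. The flask to reckon is the last recipe below.

in all of them: left-handed substrate 0.10 M; right-handed substrate 0.10 M

| charge | reagent | catalyst | added ligand | remark | time |
|---|---|---|---|---|---|
| epsilon | 0.28 M | 1 mM | 3 mM | run made earlier |  |
| zeta | 0.44 M | 1 mM | 3 mM | run made earlier |  |
| gamma | 0.20 M | 2 mM | 3 mM | run made earlier |  |
| flask | 0.200 M | 1.0 mM | 3.0 mM |  | 20 h |

| run | time / h | left-handed substrate / % | right-handed substrate / % |
|---|---|---|---|
| epsilon | 2.00 | 48.0 | 48.5 |
| epsilon | 4.00 | 46.9 | 47.0 |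
| epsilon | 6.00 | 44.7 | 47.6 |
| epsilon | 8.00 | 43.7 | 45.1 |
| epsilon | 10.0 | 41.9 | 44.4 |
| epsilon | 12.0 | 41.4 | 44.0 |
| zeta | 0.833 | 49.2 | 48.6 |
| zeta | 2.50 | 46.8 | 48.2 |
| zeta | 4.00 | 44.6 | 46.9 |
| zeta | 6.00 | 42.0 | 44.2 |
| zeta | 10.0 | 38.2 | 42.0 |
| zeta | 12.0 | 35.9 | 41.0 |
| gamma | 2.50 | 44.4 | 46.7 |
| gamma | 5.00 | 40.0 | 44.2 |
| gamma | 8.00 | 37.1 | 42.4 |
| gamma | 10.0 | 34.7 | 40.0 |
| gamma | 12.0 | 32.2 | 38.0 |

(readings scatter by 0.5 percentage points)

- part of the left-handed substrate and right-handed substrate charged together that has reacted at 20 h
- excess of left-handed product over right-handed product in the product at 20 h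
- excess of right-handed substrate over left-handed substrate among what is left of the two at 20 h

- catalyst is single-handed; left-handed substrate and right-handed substrate are mirror images of each other, charged as a racemate, each of them at the stated concentration
- the analysis behind the earlier runs scatters by 0.5 percentage points, standard deviation
- an excess is the difference of the two amounts in percent of their sum
- an excess is below zero if the other one leads

For the left-handed substrate to lead among what remains, more of its own charge would have to survive than of the right-handed substrate's. If each substrate reacts first order in itself with the same reagent and catalyst, those shared factors cancel when you divide the two rates and integrate. The fractions left, f, then obey ln f(left) = s ln f(right). The scattered gamma readings at 12.0 h give 1.60 for s, the selectivity factor, which is the logarithm of the left-handed fraction left divided by that of the right-handed fraction left. The opposite outcome needs s below 1, and this gamma reading stands 0.600 above that line. The zeta readings, with different reagent and catalyst, give 1.67.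

My own reckoning uses zeta, which shares the flask's catalyst and added ligand. I take the logarithmic loss of right-handed substrate as proportional to c(reagent) times time, holding reagent at its charge in both, though it falls. Zeta then gives 0.0376 M⁻¹ h⁻¹. For the flask at 20 h, I reckon from that 86.0% of the right-handed substrate left and, through s, 78.6% of the left-handed. So I expect c near 17.7%, eS near 4.50% and eP near 20.9%. The first product formed should carry an excess of 23.2%.

The forecast, holding that “reagent is roughly first order”, gives c 17.1%, eP 20.4% and eS 4.2%.

The flask gives c 17.5%, eP 14.7% and eS 4.45%.

    reagent + catalyst + left-handed substrate → catalyst + left-handed product (k = 960 M⁻² h⁻¹)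
    reagent + catalyst + right-handed substrate → catalyst + right-handed product (k = 600 M⁻² h⁻¹)
    2 reagent → homo dimer (k = 0.0150 M⁻¹ h⁻¹)
    left-handed product ⇌ right-handed product (k = 0.0170 h⁻¹)
    catalyst + added ligand ⇌ idle complex, settled at all times (K = 6200 M⁻¹)

The product excess in the flask stood at 22.1% after 2.00 h, then reached 14.7% at 20 h, while the left-handed and right-handed products interconverted with a relaxation half-life, both ways together, of 20.4 h. At 20 h the flask's remaining fractions give s = 1.60, and the neighbouring flask charged with 0.80 M of reagent, at 49.0% conversion, gives s = 1.60.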